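The flask cannot be read off either earlier run, for its 20 mM of each substrate lies between the 13 mM of eta and the 30 mM of zeta.

all flasks: free catalyst 40 µM

| run | left-handed substrate | right-handed substrate | solid reagent | remark | time |
|---|---|---|---|---|---|
| eta | 13 mM | 13 mM | 40 mM | run made earlier |  |
| zeta | 30 mM | 30 mM | 40 mM | run made earlier |  |
| flask | 20 mM | 20 mM | 40.0 mM |  | 8.0 min |

| run | time / min | left-handed product / % | right-handed product / % | left-handed substrate / % |
|---|---|---|---|---|
| eta | 0.417 | 0.3 | 0 | 50.4 |
| eta | 1.33 | 3.1 | 2.5 | 47.3 |
| eta | 2.50 | 6.2 | 6.8 | 43.8 |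
| eta | 4.00 | 10.7 | 11.5 | 37.7 |
| eta | 5.00 | 15.2 | 15.4 | 35.3 |
| eta | 6.00 | 18.7 | 17.8 | 32.1 |
| zeta | 1.00 | 1.4 | 1.1 | 49.0 |
| zeta | 2.00 | 2.3 | 2.4 | 47.1 |
| zeta | 3.00 | 4.4 | 4.9 | 46.1 |
| zeta | 4.00 | 6.6 | 6.6 | 43.4 |
| zeta | 5.00 | 8.5 | 7.8 | 42.4 |
| zeta | 6.00 | 10.2 | 9.1 | 38.6 |

(standard deviation of a reading: 0.5 percentage points)

- excess of left-handed product over right-handed product in the product at 10 s
- excess of left-handed product over right-handed product in the product at 8.0 min
- part of the left-handed substrate and right-handed substrate charged together that has reacted at 8.0 min

- free catalyst is single-handed; left-handed substrate and right-handed substrate are mirror images of each other, charged as a racemate, each of them at the stated concentration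
- solid, in amounts per volume of the solution: solid reagent
- the numbers in the tables scatter with a standard deviation of 0.5 percentage points
- at the start none of the solid reagent is in solution
- an excess is the difference of the two amounts in percent of their sum
- an excess is below zero if the other one leads

Each curve can be replaced by its mean, the product of both hands at the last reading divided by that time. Eta gives 1.58 mM min⁻¹ and zeta 1.93 mM min⁻¹, so more than twice the substrate raises the rate by a factor of just 1.22. A straight line between the two runs gives the flask 1.73 mM min⁻¹: this is the mean product rate, a zero-order stand-in for the curve. Zeta's later readings run at 2.00 mM min⁻¹, slightly faster than its mean, so the stand-in errs low, and by little.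

Over 8.0 min this reckoning makes 13.8 mM of product, or 34.5% of the substrates charged. It says nothing of handedness. The forecast, on its own saturation fit, gives 35% reacted, with excesses of 0% at 10 s and 1% at 8.0 min, noting: "More than doubling the substrate barely changes the rate".

The flask gives 37.6% reacted, with excesses of 2.66% and 1.22%, so the forecast stands.

    free catalyst + left-handed substrate ⇌ catalyst intermediate A (K = 22.0 M⁻¹, k = 930 M⁻¹ s⁻¹)
    free catalyst + right-handed substrate ⇌ catalyst intermediate B (K = 51.0 M⁻¹, k = 1500 M⁻¹ s⁻¹)
    partner + catalyst intermediate A → free catalyst + left-handed product (k = 760 M⁻¹ s⁻¹)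
    partner + catalyst intermediate B → free catalyst + right-handed product (k = 310 M⁻¹ s⁻¹)
    solid reagent ⇌ partner, rate k5*(cs5 - [partner]) while solid is left; crystals form when [partner] > cs5 (solubility = 12.0 mM, k = 0.00590 s⁻¹)
    partner → decomposed reagent (k = 0.00340 s⁻¹)

The flask's own mean rate is 1.88 mM min⁻¹, a little above the mean product rate. Each product takes one partner, so 13.8 mM is about a third of the solid reagent charged, and at 8.00 min the solid still stands at 38.8% of its charge. With 10 mM of solid reagent, the same 13.8 mM exceeds the charge, so there the solid reagent is the limiting reagent, and its charge puts the ceiling on reaction at 25.0%. That neighbour reaches 18.6%, with solid reagent at 0% and 2.53 mM of decomposed reagent standing.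

All runs were computed for an exercise, noise included.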